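**Retrosynthetic overview**
1. The target is an oxolane: O1, C2 (ring A = 3-hydroxy-4,5-dimethoxyphenyl), C3 (Me), C4 (Me), C5 (ring B = 3,4,5-trimethoxyphenyl). It is (2R,3S,4S,5S), that is 2,3-cis, 3,4-trans, 4,5-trans, with the two aryl groups 2,5-cis.
2. The strategy rests on the trans C4(Me)–C5(ring B) edge, which is the C=C of (E)-isoelemicin. O1, C2 (ring A) and C3 are the ketone oxygen, ketone carbon and diazo carbon of an aroyl diazoacetate, and its ester is the latent C3 methyl group. The oxolane is the only ring built, and it closes in one step by forming C3–C4 and O1–C5.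
3. The C2=C3 enol ether is then saturated by syn hydrogenation on the face opposite ring B. This fixes the contra-thermodynamic 2,3-cis pair and makes C3/C4 trans. Acid/silane reduction is not used, because it sets C2 and C3 in separate cationic events in a medium that lets benzylic ethers of electron-rich 2,5-diaryloxolanes drift to the all-trans isomer.
4. The end game is CO2Me → CH2OH → CH2OMs → CH3, followed by neutral O-debenzylation.
5. The diazo keto ester comes from benzylation, crossed Claisen condensation and diazo transfer. Isoelemicin comes from one stereoretentive Suzuki–Miyaura coupling.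

Key step: step 5

Assumption: the sense of induction of Rh2(PTTL)4 (dirhodium tetrakis[N-phthaloyl-tert-leucinate]) in this annulation is not known; one catalyst enantiomer is taken to give the (4S,5S) product, and the first run is to establish which.

**Step 1**
Reactants: 1 methyl 3-hydroxy-4,5-dimethoxybenzoate
Product: 2 methyl 3-(benzyloxy)-4,5-dimethoxybenzoate
Conditions: BnBr, K2CO3, DMF, 25 °C
Reagents that add atoms: benzyl bromide, BrCc1ccccc1
Why: Williamson ether synthesis in which only the phenol is deprotonated by K2CO3, and the benzyl ether is chosen because it should survive base, the carbenoid step, platinum-catalysed hydrogenation and hydride reagents and leaves at the end under neutral conditions.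

**Step 2**
Reactants: 2 methyl 3-(benzyloxy)-4,5-dimethoxybenzoate; 3 methyl acetate
Product: 5 methyl 3-[3-(benzyloxy)-4,5-dimethoxyphenyl]-3-oxopropanoate, via methyl acetate lithium enolate 4 (not isolated)
Conditions: LiHMDS (3.2 equiv), 3 (1.6 equiv), THF, −78 °C; then 2, −78 → 0 °C; 1 M HCl
Reagents that add atoms: none
Why: Crossed Claisen condensation in which the preformed enolate 4 can only be acylated productively by the non-enolisable benzoate 2, and the surplus amide base drives the equilibrium by deprotonating the β-keto ester as it forms.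

**Step 3**
Reactants: 5 methyl 3-[3-(benzyloxy)-4,5-dimethoxyphenyl]-3-oxopropanoate
Product: 6 methyl 2-diazo-3-[3-(benzyloxy)-4,5-dimethoxyphenyl]-3-oxopropanoate
Conditions: p-ABSA, Et3N, MeCN, 0 → 25 °C
Reagents that add atoms: 4-acetamidobenzenesulfonyl azide (p-ABSA), CC(=O)Nc1ccc(cc1)S(=O)(=O)N=[N+]=[N-]
Why: Regitz diazo transfer to an active methylene compound, a standard and mild entry to 2-diazo-1,3-dicarbonyl compounds that touches no other group.

**Step 4**
Reactants: 7 5-bromo-1,2,3-trimethoxybenzene; 8 (E)-prop-1-enylboronic acid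
Product: 9 (E)-isoelemicin, 1,2,3-trimethoxy-5-[(E)-prop-1-enyl]benzene
Conditions: PdCl2(dppf) (3 mol %), K2CO3, 1,4-dioxane–H2O, 85 °C
Reagents that add atoms: none
Why: Suzuki–Miyaura coupling proceeds with retention of the alkenylboron geometry, so the pure E alkene should be obtained in one step without a separate isomerisation.

**Step 5**
Reactants: 6 methyl 2-diazo-3-[3-(benzyloxy)-4,5-dimethoxyphenyl]-3-oxopropanoate; 9 (E)-isoelemicin
Product: 10 methyl (4S,5S)-2-[3-(benzyloxy)-4,5-dimethoxyphenyl]-4-methyl-5-(3,4,5-trimethoxyphenyl)-4,5-dihydrofuran-3-carboxylate (4,5-trans)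
Conditions: Rh2(PTTL)4 (1 mol %; the antipode that leads to the 4S,5S series), 9 (2 equiv), 4 Å MS, CH2Cl2, 25 °C, 6 added over 8 h
Reagents that add atoms: none
Why: Proposed new method: the divalent rhodium carboxylate expels N2 from 6 to give an electrophilic keto ester carbenoid, the methyl-bearing carbon of 9 attacks the carbenoid carbon (C3–C4) because only this regiochemistry puts the positive charge on the benzylic carbon stabilised by ring B, and the enolate oxygen of the aroyl group then captures that cation (O1–C5). The closest known reaction types are the racemic rhodium carboxylate formal (3+2) annulation of 2-diazo-1,3-dicarbonyl compounds with electron-rich alkenes, its Mn(OAc)3 radical-polar counterpart, and the highly enantioselective cyclopropanation of styrenes with aroyl diazoacetates under phthalimido-tert-leucinate dirhodium catalysts, so what is new is high enantioselectivity in the dihydrofuran-forming mode on a 1,2-disubstituted styrene. The oxolane ring closes by 5-exo-trig attack of the enolate oxygen on the para-quinoid benzylic cation, and any donor–acceptor cyclopropane formed by competing closure at carbon should reopen at the same benzylic bond (Cloke–Wilson ring expansion) and end in the same product. C4 is fixed in the C–C bond-forming event by the chiral pocket of the four N-phthaloyl-tert-leucinate ligands, which selects one alkene face, and C5 follows from C4 because the cation closes through the rotamer in which ring B and the C4 methyl group are anti, giving the trans (4S,5S) product. The step needs chemoselectivity for the alkene over the electron-rich arenes and the benzyl ether, secured by slow addition of 6 to an excess of the more nucleophilic styrene, regioselectivity, secured by ring B, and closure at oxygen rather than carbon, favoured by the stabilised cation and the conjugated 2-aryl enol ether ester that results.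

**Step 6**
Reactants: 10 methyl (4S,5S)-2-[3-(benzyloxy)-4,5-dimethoxyphenyl]-4-methyl-5-(3,4,5-trimethoxyphenyl)-4,5-dihydrofuran-3-carboxylate
Product: 11 methyl (2R,3S,4S,5S)-2-[3-(benzyloxy)-4,5-dimethoxyphenyl]-4-methyl-5-(3,4,5-trimethoxyphenyl)oxolane-3-carboxylate (2,3-cis, 3,4-trans, 4,5-trans)
Conditions: H2 (4 atm), PtO2 (10 mol %), EtOAc, 25 °C
Reagents that add atoms: none
Why: Heterogeneous syn hydrogenation of a 2-aryl-4,5-dihydrofuran-3-carboxylate delivers both hydrogens from the metal surface to one face, so ring A and the ester must end cis (C2 R, C3 S), and the flat ring A–C2=C3–CO2Me π system is expected to adsorb on the face opposite the pseudoaxial ring B (the face carrying only the C4 methyl group), because adsorption on the other face would drive ring B into the surface and press ring A, the ester and the C4 methyl group together on the far side, while platinum in a neutral solvent should spare the benzyl ether and the benzylic ring C–O bonds.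

**Step 7**
Reactants: 11 methyl (2R,3S,4S,5S)-2-[3-(benzyloxy)-4,5-dimethoxyphenyl]-4-methyl-5-(3,4,5-trimethoxyphenyl)oxolane-3-carboxylate
Product: 12 [(2R,3R,4S,5S)-2-[3-(benzyloxy)-4,5-dimethoxyphenyl]-4-methyl-5-(3,4,5-trimethoxyphenyl)oxolan-3-yl]methanol
Conditions: LiAlH4, THF, 0 °C; then H2O, aq NaOH
Reagents that add atoms: none
Why: Ester reduction with LiAlH4 is fast at 0 °C, so the epimerisable C3 centre next to the ester should not be disturbed and all four centres are retained (the C3 descriptor becomes R only because CH2OH ranks differently from CO2Me).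

**Step 8**
Reactants: 12 [(2R,3R,4S,5S)-2-[3-(benzyloxy)-4,5-dimethoxyphenyl]-4-methyl-5-(3,4,5-trimethoxyphenyl)oxolan-3-yl]methanol
Product: 13 [(2R,3R,4S,5S)-2-[3-(benzyloxy)-4,5-dimethoxyphenyl]-4-methyl-5-(3,4,5-trimethoxyphenyl)oxolan-3-yl]methyl methanesulfonate
Conditions: MsCl, Et3N, CH2Cl2, 0 °C
Reagents that add atoms: methanesulfonyl chloride, CS(=O)(=O)Cl
Why: Sulfonylation of a primary alcohol under basic conditions, which avoids any acid that could ionise the benzylic C2–O or C5–O bonds.

**Step 9**
Reactants: 13 [(2R,3R,4S,5S)-2-[3-(benzyloxy)-4,5-dimethoxyphenyl]-4-methyl-5-(3,4,5-trimethoxyphenyl)oxolan-3-yl]methyl methanesulfonate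
Product: 14 (2R,3S,4S,5S)-2-[3-(benzyloxy)-4,5-dimethoxyphenyl]-3,4-dimethyl-5-(3,4,5-trimethoxyphenyl)oxolane
Conditions: LiEt3BH, THF, 0 → 25 °C; then H2O
Reagents that add atoms: none
Why: SN2 displacement of a primary mesylate by the strongly nucleophilic hydride of LiEt3BH, the usual way to turn hydroxymethyl groups of oxolane lignans into methyl groups, takes place outside the stereocentres and under basic conditions, so the 2,3-cis arrangement is kept (C3 returns to the descriptor S).

**Step 10**
Reactants: 14 (2R,3S,4S,5S)-2-[3-(benzyloxy)-4,5-dimethoxyphenyl]-3,4-dimethyl-5-(3,4,5-trimethoxyphenyl)oxolane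
Product: 15 5-[(2R,3S,4S,5S)-3,4-dimethyl-5-(3,4,5-trimethoxyphenyl)oxolan-2-yl]-2,3-dimethoxyphenol (target)
Conditions: H2 (1 atm), Pd/C (10 wt %), EtOAc–MeOH, 25 °C
Reagents that add atoms: none
Why: Hydrogenolysis of an aryl benzyl ether over Pd/C at 1 atm is much faster than cleavage of the hindered secondary benzylic C–O bonds of a 2,5-diaryloxolane and is neutral, so the contra-thermodynamic C2 centre should not epimerise.

**Compound list**
1 | methyl 3-hydroxy-4,5-dimethoxybenzoate | COC(=O)c1cc(O)c(OC)c(OC)c1 | starting material
2 | methyl 3-(benzyloxy)-4,5-dimethoxybenzoate | COC(=O)c1cc(OCc2ccccc2)c(OC)c(OC)c1 | intermediate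
3 | methyl acetate | COC(C)=O | starting material
4 | methyl acetate lithium enolate | [Li+].[O-]C(=C)OC | intermediate
5 | methyl 3-[3-(benzyloxy)-4,5-dimethoxyphenyl]-3-oxopropanoate | COC(=O)CC(=O)c1cc(OCc2ccccc2)c(OC)c(OC)c1 | intermediate
6 | methyl 2-diazo-3-[3-(benzyloxy)-4,5-dimethoxyphenyl]-3-oxopropanoate | COC(=O)C(=[N+]=[N-])C(=O)c1cc(OCc2ccccc2)c(OC)c(OC)c1 | intermediate
7 | 5-bromo-1,2,3-trimethoxybenzene | COc1cc(Br)cc(OC)c1OC | starting material
8 | (E)-prop-1-enylboronic acid | C/C=C/B(O)O | starting material
9 | (E)-isoelemicin | C/C=C/c1cc(OC)c(OC)c(OC)c1 | intermediate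
10 | methyl (4S,5S)-2-[3-(benzyloxy)-4,5-dimethoxyphenyl]-4-methyl-5-(3,4,5-trimethoxyphenyl)-4,5-dihydrofuran-3-carboxylate | O1C(c2cc(OCc3ccccc3)c(OC)c(OC)c2)=C(C(=O)OC)[C@H](C)[C@H]1c4cc(OC)c(OC)c(OC)c4 | intermediate
11 | methyl (2R,3S,4S,5S)-2-[3-(benzyloxy)-4,5-dimethoxyphenyl]-4-methyl-5-(3,4,5-trimethoxyphenyl)oxolane-3-carboxylate | COc1cc([C@@H]2O[C@H](c3cc(OC)c(OC)c(OC)c3)[C@@H](C)[C@@H]2C(=O)OC)cc(OCc4ccccc4)c1OC | intermediate
12 | [(2R,3R,4S,5S)-2-[3-(benzyloxy)-4,5-dimethoxyphenyl]-4-methyl-5-(3,4,5-trimethoxyphenyl)oxolan-3-yl]methanol | COc1cc([C@@H]2O[C@H](c3cc(OC)c(OC)c(OC)c3)[C@@H](C)[C@@H]2CO)cc(OCc4ccccc4)c1OC | intermediate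
13 | [(2R,3R,4S,5S)-2-[3-(benzyloxy)-4,5-dimethoxyphenyl]-4-methyl-5-(3,4,5-trimethoxyphenyl)oxolan-3-yl]methyl methanesulfonate | COc1cc([C@@H]2O[C@H](c3cc(OC)c(OC)c(OC)c3)[C@@H](C)[C@@H]2COS(C)(=O)=O)cc(OCc4ccccc4)c1OC | intermediate
14 | (2R,3S,4S,5S)-2-[3-(benzyloxy)-4,5-dimethoxyphenyl]-3,4-dimethyl-5-(3,4,5-trimethoxyphenyl)oxolane | COc1cc([C@@H]2O[C@H](c3cc(OC)c(OC)c(OC)c3)[C@@H](C)[C@@H]2C)cc(OCc4ccccc4)c1OC | intermediate
15 | 5-[(2R,3S,4S,5S)-3,4-dimethyl-5-(3,4,5-trimethoxyphenyl)oxolan-2-yl]-2,3-dimethoxyphenol | COc1cc([C@@H]2O[C@H](c3cc(OC)c(OC)c(OC)c3)[C@@H](C)[C@@H]2C)cc(O)c1OC | target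

Total step count: 10. Longest linear sequence: 9 (steps 1–3 and 5–10).

**Steps most likely to fail**

**Step 5.** A 1,2-disubstituted styrene is a slow trap. The carbenoid may therefore be lost to dimerisation, Wolff rearrangement or attack on the electron-rich arenes. Ring closure may also stop at the cyclopropane stage, and the ligand pocket may discriminate poorly between the alkene faces.

The fallback sets out from keto ester 5 and isoelemicin 9 and uses the known oxidative radical (3+2) annulation. Mn(OAc)3 dihydrate in acetic acid at 70 °C generates the keto ester radical. This radical adds to the methyl-bearing alkene carbon, the benzylic radical is oxidised to the cation, and the enol oxygen closes the ring trans. The product is the racemate, that is 10 together with the (4R,5R)-enantiomer of the dihydrofuran ester F1. The two are separated by preparative HPLC on a cellulose tris(3,5-dimethylphenylcarbamate) phase, and the route is rejoined at 10.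

**Step 6.** Hydrogen may be delivered to the face opposite the C4 methyl group instead of the face opposite ring B, which is poor facial selectivity. Uptake by the tetrasubstituted push–pull alkene may be slow. Long exposure may also start loss of the benzyl group.

The fallback replaces substrate control on a surface by catalyst control in solution and sets out from 10. Saponification (LiOH, THF–MeOH–H2O, 60 °C) gives the (4S,5S)-dihydrofuran-3-carboxylic acid F2. Carboxylate-directed asymmetric hydrogenation of this tetrasubstituted unsaturated acid follows, with [Ir(cod)(L*)]BArF (L* = spiro phosphine–oxazoline ligand SIPHOX, BArF = tetrakis[3,5-bis(trifluoromethyl)phenyl]borate), H2 and Et3N in MeOH. The ligand enantiomer is chosen so that hydrogen arrives opposite ring B. This gives the (2R,3S,4S,5S)-oxolane-3-carboxylic acid F3. LiAlH4 reduction of F3 rejoins the route at 12.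

**Step 2.** Self-condensation and decay of the acetate enolate may outrun acylation by the electron-rich, sluggish benzoate.

The fallback sets out from 2 and uses a decarboxylative Claisen condensation (Masamune–Brooks type). LiOH hydrolysis gives 3-(benzyloxy)-4,5-dimethoxybenzoic acid F4. Carbonyldiimidazole in THF converts it into the acyl imidazolide F5. F5 is treated with the magnesium enolate prepared from potassium methyl malonate, MgCl2 and Et3N. Loss of CO2 on work-up gives the keto ester, and the route is rejoined at 5.

**Further compounds**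
F1 | step 5 | methyl (4R,5R)-2-[3-(benzyloxy)-4,5-dimethoxyphenyl]-4-methyl-5-(3,4,5-trimethoxyphenyl)-4,5-dihydrofuran-3-carboxylate | O1C(c2cc(OCc3ccccc3)c(OC)c(OC)c2)=C(C(=O)OC)[C@@H](C)[C@@H]1c4cc(OC)c(OC)c(OC)c4
F2 | step 6 | (4S,5S)-2-[3-(benzyloxy)-4,5-dimethoxyphenyl]-4-methyl-5-(3,4,5-trimethoxyphenyl)-4,5-dihydrofuran-3-carboxylic acid | O1C(c2cc(OCc3ccccc3)c(OC)c(OC)c2)=C(C(=O)O)[C@H](C)[C@H]1c4cc(OC)c(OC)c(OC)c4
F3 | step 6 | (2R,3S,4S,5S)-2-[3-(benzyloxy)-4,5-dimethoxyphenyl]-4-methyl-5-(3,4,5-trimethoxyphenyl)oxolane-3-carboxylic acid | COc1cc([C@@H]2O[C@H](c3cc(OC)c(OC)c(OC)c3)[C@@H](C)[C@@H]2C(=O)O)cc(OCc4ccccc4)c1OC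
F4 | step 2 | 3-(benzyloxy)-4,5-dimethoxybenzoic acid | OC(=O)c1cc(OCc2ccccc2)c(OC)c(OC)c1
F5 | step 2 | [3-(benzyloxy)-4,5-dimethoxyphenyl](imidazol-1-yl)methanone | O=C(n1ccnc1)c2cc(OCc3ccccc3)c(OC)c(OC)c2
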